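At the first reading, 0.500 h, the north-west run already held 36.6% of target, so the opening was fast.

the same everywhere: starting material 0.50 M
- north-west: partner 0.75 M; rival reagent 1.2 M; run made earlier
- flask: partner 0.750 M; rival reagent 0.600 M; time 20 h

- north-west (time / h: target / %): 0.500: 36.6; 1.50: 38.7; 3.00: 32.4; 4.00: 29.2; 6.00: 24.6

(readings scatter by 1 percentage point)

* the moment within 20 h at which there is most target
* the amount of target, in percent of the starting material charged, at that time
* earliest time at which at least nineteen twentieths of that best amount are there
* latest time at which they still are

In those first instants I took it that partner and rival reagent were pulling on the same starting material. In the middle of the run the rise nearly stopped: the highest reading, 38.7% at 1.50 h, stands 2.1 percentage points above the first, against a scatter of 1 point. Target then fell to 24.6% at 6.00 h. I took that fall to come after the split, so I read the highest reading as the split and carried one number from it.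

preference = 0.631 × 1.2 M / 0.75 M = 1.01

This preference, the target made per unit of starting material taken by the rival at equal strengths of partner and rival, a selectivity factor, is a reading and carries the scatter. For the flask I scaled it by the charges.

target to rival's share = 1.01 × 0.750 M / 0.600 M = 1.26

target share = 55.8%

Then I put that share back in, taking one of partner or rival per starting material used. At the midpoint of that use, c partner over c rival reagent is 1.25, against 1.25 as charged, so I stopped after that round. My line gave a height and no times.

The forecast held that “the rival must take starting material in parallel”. It gave a peak of 56% at 1.3 h, with a window from 0.75 h to 2.3 h.

The flask gave 52.1% at 1.35 h, with a window from 0.756 h to 2.64 h.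

    starting material + partner ⇌ target (K = 20.0 M⁻¹, k = 0.0501 M⁻¹ min⁻¹)
    starting material + rival reagent → side product (k = 0.0430 M⁻¹ min⁻¹)

The forecast stood on all four counts, and the preference, from one reading and the charges, put the flask's peak 3.7 points too high. Taking away the reaction of starting material with rival reagent to side product lifts this flask's peak from 52.1% to 86.4%, a change of 34 points and the largest single effect.

On the neighbour charged with 2.4 M of rival reagent, the preference gives a target share of 24.0%. That neighbour's computed best is 24.7%.

The runs are calculated for substances that don't exist, and the scatter is random.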